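Slowness opened the meeting and was soon set aside: the zeta readings of Q stand flat from 1.33 min on, so the chair asked about the split between Q and G at the end, not about speed.

in all of them: X 0.43 mM

| charge | L | D | Z | temperature | remark | time |
|---|---|---|---|---|---|---|
| zeta | 0.50 M | 0.35 M | 0.50 M | 10 °C | run made earlier |  |
| eta | 0.25 M | 0.35 M | 0.50 M | 25 °C | run made earlier |  |
| gamma | 0.38 M | 0.35 M | 0.50 M | 10 °C | run made earlier |  |
| ash | 0.50 M | 0.350 M (in portions, 3, over 1.5 min) | 0.500 M | 25 °C | first portion at the start, last at 1.5 min | 2.5 min |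
| alder | 0.50 M | 0.350 M | 0.500 M | 25 °C | everything together at the start | 2.5 min |
| birch | 0.50 M | 0.350 M (fed, over 1.5 min) | 0.500 M | 25 °C | all else is in the flask from the start; the feed brings no volume worth counting | 2.5 min |
| elm | 0.50 M | 0.350 M | 0.500 M (fed, over 1.5 min) |  | the addition at −5 °C, then warmed to 25 °C; the feed brings no volume worth counting | 2.5 min |

zeta run (percent of the L charged)

| time / min | Q / % | G / % |
|---|---|---|
| 1.33 | 50 | 8 |
| 3.00 | 47 | 7 |
| 4.00 | 48 | 6 |
| 5.00 | 51 | 10 |

eta run (percent of the L charged)

| time / s | Q / % | G / % |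
|---|---|---|
| 15.0 | 60 | 9 |
| 40.0 | 67 | 14 |
| 80.0 | 73 | 13 |
| 120 | 71 | 15 |

gamma run (percent of the L charged)

| time / min | Q / % | G / % |
|---|---|---|
| 0.333 | 48 | 7 |
| 0.667 | 54 | 7 |
| 2.00 | 60 | 8 |
| 4.00 | 64 | 10 |

(scatter of a reading: 1.5 percentage points)

* which flask leads in share of Q in Q plus G ("all alike" within 1.5 percentage points) (ash / alder / birch / elm / all alike)
* share of Q in Q plus G at the end, ash
* share of Q in Q plus G at the end, alder
* share of Q in Q plus G at the end, birch
* share of Q in Q plus G at the end, elm

- a reading or a percentage of Q counts all its forms, free or not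

I proposed one number, r, the Q made per G made (the selectivity factor), with the share of Q being r over r plus one. Pooling the readings of each run, I read 6.32 from zeta and 7.06 from gamma. Their c_L differ, but the scatter on the small G readings covers that gap, so I joined them into 6.70 at 10 °C. Eta, which differs in c_L as well as in temperature, gave 5.31 at 25 °C, so I read r higher in the two colder runs and took that as an effect of temperature, knowing the readings could not separate the two.

I then pointed out that −5 °C lies as far below 10 °C as 10 °C lies below 25 °C. Taking the same factor for each equal fall in temperature, I estimated r at −5 °C as 8.44; this cold ratio, the Q made per G made at −5 °C, was what I carried forward. Gamma, at 10 °C, already held 48% of Q at 0.333 min, a time shorter than the 1.5 min of cold addition in elm, so I expected elm to make much of its Q in the cold. I therefore committed to 89.4% for elm and 84.2% for the warm flasks, with elm leading.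

The forecast differed, giving 85.5% for ash, 85% for alder, 85.5% for birch and 86% for elm, and its verdict was all alike. Its ground, in its own words: “D and Z were never varied, so their orders are unknown, and any dosing effect is unproven”.

    L + D + X → X + Q (k = 1000 L² mol⁻² s⁻¹, Ea = 36.0 kJ mol⁻¹)
    Z + D + X → X + E (k = 200 L² mol⁻² s⁻¹, Ea = 36.0 kJ mol⁻¹)
    L + D → G (k = 0.0790 L mol⁻¹ s⁻¹, Ea = 49.0 kJ mol⁻¹)
    X + Q ⇌ J (K = 2.10 L mol⁻¹, k = 0.160 L mol⁻¹ s⁻¹, Ea = 67.0 kJ mol⁻¹, ΔH = −31.0 kJ mol⁻¹)
    (constants at 25 °C)

The flasks ended at 82.1% in ash, 83.5% in alder, 82.0% in birch and 89.9% in elm, so elm leads. In elm, the half-life of D by the making of Q was 0.40 min at 0.265 min, shorter than the 1.5 min of cold addition. Against the estimated cold ratio of 8.44, Q over G at the end came to 8.89 in elm and to 9.65 in a neighbour flask, the same as elm but with c_L at 1.2 M.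

(The readings were computed on assumed constants, noise included.)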